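**Numbering used throughout**

1 2,4-dihydroxybenzaldehyde · 2 prenyl bromide · 3 C3-prenylated aldehyde · 4 its C4 silyl ether · 5 salicyl alcohol · 6 sodium p-toluenesulfinate · 7 ring A sulfone · 8 3-methylbut-2-enal · 9 chromene aldehyde · 10 its silyl ether · 11 enol ether · 12 ring B arylacetaldehyde · 13 ortho-quinone methide · 14 enamine · 15 aminal · 16 lactol · 17 phenol alcohol · 18 bis-silyl isoflavan · 19 target

## Analysis of the target

Compound 19 is a (3S)-isoflavan: a chroman (ring A fused to the oxygen ring C, atoms O1, C2, C3, C4, C4a to C8a) that carries ring B at C3, and ring B is itself the benzo ring of a 2,2-dimethyl-2H-chromene. Ring A has a free hydroxyl at C7 and a prenyl group at C8, between O7 and O1. Ring B has a free hydroxyl at C2' and the pyran fused across C3'–C4' with its oxygen on C4', so both aromatic rings are C-substituted resorcinol units. C3 is the only stereocentre, a benzylic methine between two methylene groups (C2 and C4), so no neighbouring stereocentre or heteroatom can relay its configuration and it must come from a reagent or catalyst. The prenyl group next to two phenolic oxygens closes to a 2,2-dimethylchroman under acid, the chromene alkene is sensitive to acid, electrophiles, ultraviolet light and hydrogenation, and both phenols are easily oxidised. Hydrogenation is therefore excluded both for deprotection and for setting C3 by reduction of an isoflavene, and the last steps must avoid acid. The difficulty is to set an isolated benzylic stereocentre, whose proton is acidic in every carbonyl-bearing precursor, without reductive methods and with two 1,2,3,4-substituted electron-rich rings in place. The strategy rests on two features: C4 is a benzylic CH2 on C4a, ortho to the C8a–O1 oxygen, so O1–C8a–C4a–C4 is a latent ortho-quinone methide; and C2–C3 with ring B is an arylacetaldehyde with C3 as its alpha carbon.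

## Retrosynthetic reasoning

**19 from 18.** The last step only removes two silyl ethers. Fluoride is the one deprotection that leaves the prenyl group, the chromene alkene and both electron-rich rings alone. Both oxygens are carried as triisopropylsilyl rather than tert-butyldimethylsilyl ethers. The aryl tert-butyldimethylsilyl ether is the silyl ether most easily lost to carbonate, alkoxide and aqueous acid, all of which occur on the way. The C2' silyl group also sits close to the primary hydroxyl of 17, where a small silyl group could migrate.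

**18 from 17.** The O1–C2 bond is cut. Forward, an intramolecular Mitsunobu etherification closes ring C at a primary carbon, so C3 is not touched. The C2' oxygen must still be silylated at this point, because a free C2' phenol would compete by closing a five-membered dihydrobenzofuran onto the same carbon. This leaves the C8a hydroxyl as the only free phenol in 17.

**17 from 16.** The key step delivers C2 at the aldehyde level, as the lactol 16. Direct ionic deoxygenation of 16 would need acid and would pass through an oxocarbenium ion that can lose the C3 proton. Hydride reduction to 17 followed by reclosure is therefore preferred. The reduction also removes the epimerisable alpha-aryl aldehyde function as soon as it has formed.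

**16 from 7 and 12.** C3–C4 and O1–C2 are cut together. The cut is placed here because the only stereocentre lies between an acceptor carbon (C4, the methide CH2 of 13) and a donor carbon (C3, the enamine carbon of 14), so the stereocentre is set in the bond-forming event by a chiral secondary amine. The two halves are of equal size and both are derived from 1. Forward, base must release 13 from the bench-stable sulfone 7 slowly, the enamine 14 must add to it on one face, and the phenoxide must close ring C to the aminal 15, which hydrolyses to 16.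

**7 from 5, 4, 3, 1 and 2.** The sulfone 7 comes from the salicyl alcohol 5 and the sulfinate 6 by acid-mediated substitution, and 5 comes from the aldehyde 4 by reduction. The silyl group of 4 is placed on the C4 hydroxyl of 3, the one not hydrogen-bonded to the formyl group. Compound 3 is the C-prenylation product of 1 with 2 at the carbon between the two oxygens, which becomes C8 of the target.

**12 from 11, 10, 9, 1 and 8.** The acetaldehyde 12 is the one-carbon homologue of the aldehyde 10 through the enol ether 11. Compound 10 is the silyl ether of 9. Compound 9 is formed from 1 and 8 by condensation at the same carbon between the oxygens and oxa-6π ring closure through the non-chelated C4 oxygen. The chelated hydroxyl is left over and becomes the C2' hydroxyl of the target.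

## Alternatives that were turned down

**Alternative 1:** Ring A is not bought but built by a benzannulation. The disconnection cuts C8a–C8, C6–C7 and C8a–C4a. Forward, irradiation of the diazo enone A1 triggers a Wolff rearrangement to a vinylketene, which adds across the siloxyalkyne A2. The resulting vinylcyclobutenone opens and recloses by 6π electrocyclisation to the phenol A3. In its favour, the substitution pattern of ring A is unambiguous: the prenyl group lies between a free C8a hydroxyl and a silylated C7 oxygen, exactly as the later ring C closure needs. On this point it is stronger than the chosen route, whose C-prenylation in step 1 is only moderately regioselective; the chosen route accepts that loss in the first step on the cheapest material. Against it, the key step does not create C3, so the stereocentre would have to be set earlier by a separate asymmetric step within the long linear sequence to A1. The photochemical step would also be run on a 2H-chromene, a chromophore that itself ring-opens under ultraviolet light, and beside a prenyl alkene that can intercept a ketene. The methoxymethyl ether in A3 would have to be removed by acid at the end, next to the prenyl group. The chosen strategy uses the aromatic rings as they come in 1 and keeps its risk in the one step that makes the stereocentre.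

**Alternative 2:** The O1–C2 bond and the C3–H bond are formed last. Single-electron oxidation of the 2-arylallyl alkene of A4 by an excited acridinium photooxidant lets the C8a phenol attack the terminal CH2, and a chiral thiol then delivers hydrogen to the C3 benzylic radical to give A5. This is the shortest endgame of all: A5 is the protected target, no carbonyl-stage intermediate can epimerise, and on step economy after the key step it is stronger than the chosen route. Against it, the configuration of C3 would rest on enantioselective hydrogen-atom transfer to a tertiary benzylic radical, a form of induction without dependable precedent. The oxidant would also have to select one alkene among three oxidisable π systems. In particular the same C8a phenol sits ortho to the prenyl group, and anti-Markovnikov closure onto that alkene to a dihydrobenzofuran is the textbook case of this reaction. The chromene alkene and both resorcinol rings are also easily oxidised. The chosen strategy spends three more steps after the key step, but its stereocontrol is a well-understood steric shielding of an enamine face and all its steps are polar, so the alkenes stay out of the reaction.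

**Alternative 3:** C4–C4a and C3–C1' are formed in one three-component coupling. The aryllithium A7 and the vinylboronic ester A8 give a boronate complex. The ring A aryl group placed on palladium by oxidative addition of the triflate A6 adds to the vinyl terminus while ring B migrates from boron to carbon under the control of a chiral bisphosphine ligand, giving the secondary boronate A9. The approach is modular, and the stereocentre of A9 is configurationally robust from the moment it forms; on that point it is stronger than the chosen route, which protects C3 by lactol formation and immediate reduction. Against it, A9 still lacks C2, so a one-carbon homologation of the boronate, oxidation, ester cleavage and ring closure must follow before any deprotection. The triflate A6 requires a tetrasubstituted ring A with three differentiated oxygens, which is much harder to make than 7. Both coupling partners are ortho-substituted, which works against selectivity, and the methoxymethyl ether again has to be removed by acid. The chosen strategy forms ring C and C3 in the same operation from two fragments that each take four steps from 1.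

Key step: step 9

Remark: the facial sense of the key step is assigned from the usual steric-shielding model of diarylprolinol silyl ether enamines, under which the (S)-catalyst should give the (3S) product; the route is written on that basis.

## Route

Step 1
Reactants: 1 2,4-dihydroxybenzaldehyde; 2 prenyl bromide (1-bromo-3-methylbut-2-ene)
Product: 3 2,4-dihydroxy-3-(3-methylbut-2-en-1-yl)benzaldehyde
Conditions: KOH (10% aq), 0 °C to rt
Reagents that add atoms: none
Why: Phenolate C-alkylation in water, where hydrogen bonding to the phenoxide oxygens favours attack through carbon; C3 is ortho to both oxygens and should be the main site of C-alkylation, with the C5 and O-prenyl isomers removed by chromatography.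

Step 2
Reactants: 3 2,4-dihydroxy-3-(3-methylbut-2-en-1-yl)benzaldehyde
Product: 4 2-hydroxy-3-(3-methylbut-2-en-1-yl)-4-(triisopropylsilyloxy)benzaldehyde
Conditions: i-Pr3SiCl (1.05 equiv), imidazole, CH2Cl2, 0 °C to rt
Reagents that add atoms: triisopropylsilyl chloride, CC(C)[Si](Cl)(C(C)C)C(C)C
Why: Silylation of a phenol; the C2 hydroxyl is hydrogen-bonded to the formyl group and flanked on both sides, so the more acidic and more accessible C4 hydroxyl should react selectively.

Step 3
Reactants: 4 2-hydroxy-3-(3-methylbut-2-en-1-yl)-4-(triisopropylsilyloxy)benzaldehyde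
Product: 5 6-(hydroxymethyl)-2-(3-methylbut-2-en-1-yl)-3-(triisopropylsilyloxy)phenol
Conditions: NaBH4, THF/EtOH, 0 °C
Reagents that add atoms: none
Why: Borohydride reduction of an aryl aldehyde; the triisopropylsilyl ether and the alkene are inert, and the electron-rich salicyl alcohol is taken on without storage.

Step 4
Reactants: 5 6-(hydroxymethyl)-2-(3-methylbut-2-en-1-yl)-3-(triisopropylsilyloxy)phenol; 6 sodium p-toluenesulfinate
Product: 7 2-(3-methylbut-2-en-1-yl)-6-[(4-methylphenyl)sulfonylmethyl]-3-(triisopropylsilyloxy)phenol
Conditions: 6 (1.5 equiv), TsOH·H2O (1.2 equiv), CH2Cl2, 0 °C to rt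
Reagents that add atoms: none
Why: Acid-mediated substitution of a salicyl alcohol by sulfinate: the benzylic position, activated by the ortho hydroxyl and the para silyloxy group, ionises under the sulfinic acid formed in the flask and is captured at sulfur to give the stable sulfone. The sulfinate buffer keeps the medium too weakly acidic to close the prenyl group onto the phenol.

Step 5
Reactants: 1 2,4-dihydroxybenzaldehyde; 8 3-methylbut-2-enal
Product: 9 5-hydroxy-2,2-dimethyl-2H-chromene-6-carbaldehyde
Conditions: 8 (2 equiv), pyridine, 120 °C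
Reagents that add atoms: none
Why: Chromene annulation of a resorcinol with an enal: condensation at C3 between the two oxygens, dehydration to a dienone and oxa-6π electrocyclisation through the non-chelated C4 oxygen. The hydrogen-bonded hydroxyl stays free, which gives the angular isomer needed for ring B.

Step 6
Reactants: 9 5-hydroxy-2,2-dimethyl-2H-chromene-6-carbaldehyde
Product: 10 2,2-dimethyl-5-(triisopropylsilyloxy)-2H-chromene-6-carbaldehyde
Conditions: i-Pr3SiOTf, 2,6-lutidine, CH2Cl2, 0 °C to rt
Reagents that add atoms: triisopropylsilyl trifluoromethanesulfonate, CC(C)[Si](OS(=O)(=O)C(F)(F)F)(C(C)C)C(C)C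
Why: Silylation of a hindered, chelated phenol, for which the silyl triflate with a hindered pyridine base is reactive enough; the aldehyde and the chromene alkene are not affected.

Step 7
Reactants: 10 2,2-dimethyl-5-(triisopropylsilyloxy)-2H-chromene-6-carbaldehyde
Product: 11 6-(2-methoxyethenyl)-2,2-dimethyl-5-(triisopropylsilyloxy)-2H-chromene (E/Z mixture)
Conditions: Ph3P(CH2OMe)Cl (1.5 equiv), KOtBu, THF, 0 °C to rt
Reagents that add atoms: (methoxymethyl)triphenylphosphonium chloride, COC[P+](c1ccccc1)(c1ccccc1)c1ccccc1.[Cl-]
Why: Wittig olefination with a methoxymethylene ylide, the standard one-carbon homologation of an aryl aldehyde; the alkene geometry does not matter because both isomers hydrolyse to the same aldehyde.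

Step 8
Reactants: 11 6-(2-methoxyethenyl)-2,2-dimethyl-5-(triisopropylsilyloxy)-2H-chromene (E/Z mixture)
Product: 12 2-[2,2-dimethyl-5-(triisopropylsilyloxy)-2H-chromen-6-yl]acetaldehyde
Conditions: 2 M HCl (aq), THF, rt to 40 °C; used directly
Reagents that add atoms: water, O
Why: Acid hydrolysis of an enol ether by protonation at the aryl-bearing carbon and hydration of the oxocarbenium ion; the aryl triisopropylsilyl ether and the 2,2-dimethylchromene should tolerate dilute aqueous acid for the time needed.

Step 9
Reactants: 7 2-(3-methylbut-2-en-1-yl)-6-[(4-methylphenyl)sulfonylmethyl]-3-(triisopropylsilyloxy)phenol; 12 2-[2,2-dimethyl-5-(triisopropylsilyloxy)-2H-chromen-6-yl]acetaldehyde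
Product: 16 (3S)-3-[2,2-dimethyl-5-(triisopropylsilyloxy)-2H-chromen-6-yl]-8-(3-methylbut-2-en-1-yl)-7-(triisopropylsilyloxy)chroman-2-ol (both C2 anomers), via ortho-quinone methide 13 (not isolated), via E-enamine 14 (not isolated), via N,O-aminal 15 (not isolated)
Conditions: 12 (1.5 equiv), (S)-2-[diphenyl(trimethylsilyloxy)methyl]pyrrolidine (20 mol%), Na2CO3 (1.5 equiv, powder), CH2Cl2, 0 °C to rt; crude product taken into step 10
Reagents that add atoms: none
Why: Carbonate deprotonates the phenol of 7 and the phenoxide expels p-toluenesulfinate to give the ortho-quinone methide 13, while the secondary amine condenses with 12 to the aryl-conjugated E-enamine 14. The enamine carbon (future C3) adds to the exocyclic methide CH2 (future C4) in a Michael-type step that rearomatises ring A, and the phenoxide so formed closes ring C by 6-exo-trig attack on the iminium carbon (O1–C2) to give the aminal 15, which is hydrolysed to the lactol 16 with release of the amine. The closest known reaction type is the aminocatalytic formal [4+2] reaction of aldehyde-derived enamines with ortho-quinone methides released in situ from 2-(sulfonylmethyl)phenols, which gives chroman-2-ols. C3 is the only stereocentre that is controlled: the diphenyl(trimethylsilyloxy)methyl group of the (S)-catalyst shields one face of the s-trans E-enamine, the methide approaches the other face, and with the priorities C2 over ring B over C4 this corresponds to 3S; C2 forms as both anomers and ceases to be a stereocentre in step 10. The step needs enantiofacial selectivity at the enamine, reaction at the enamine carbon rather than benzylation of the free amine nitrogen, and cross-reaction rather than methide oligomerisation or aldehyde self-aldolisation. The first is secured by the catalyst; the others by base-limited, slow release of a methide that is unsubstituted at carbon but tempered by the para silyloxy group, in the presence of an excess of the more nucleophilic conjugated enamine. Closure to the cyclic hemiacetal takes the alpha-aryl aldehyde out of the medium and so protects C3 from enolisation.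

Step 10
Reactants: 16 (3S)-3-[2,2-dimethyl-5-(triisopropylsilyloxy)-2H-chromen-6-yl]-8-(3-methylbut-2-en-1-yl)-7-(triisopropylsilyloxy)chroman-2-ol (both C2 anomers)
Product: 17 (2S)-2-[2,2-dimethyl-5-(triisopropylsilyloxy)-2H-chromen-6-yl]-3-[2-hydroxy-3-(3-methylbut-2-en-1-yl)-4-(triisopropylsilyloxy)phenyl]propan-1-ol
Conditions: NaBH4, THF/MeOH, 0 °C, directly on crude 16
Reagents that add atoms: none
Why: Borohydride reduction of a lactol through its ring-opened hydroxy aldehyde; at 0 °C the aldehyde should be reduced as fast as it is released, so C3 has no time to epimerise, and both anomers converge on one compound.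

Step 11
Reactants: 17 (2S)-2-[2,2-dimethyl-5-(triisopropylsilyloxy)-2H-chromen-6-yl]-3-[2-hydroxy-3-(3-methylbut-2-en-1-yl)-4-(triisopropylsilyloxy)phenyl]propan-1-ol
Product: 18 (3S)-3-[2,2-dimethyl-5-(triisopropylsilyloxy)-2H-chromen-6-yl]-8-(3-methylbut-2-en-1-yl)-7-(triisopropylsilyloxy)chroman
Conditions: PPh3, DIAD, THF, 0 °C to rt
Reagents that add atoms: none
Why: Intramolecular Mitsunobu etherification: the only free phenol displaces the activated primary hydroxyl in a 6-exo-tet closure that re-forms O1–C2. The reaction is at C2, so the configuration of C3 is unchanged.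

Step 12
Reactants: 18 (3S)-3-[2,2-dimethyl-5-(triisopropylsilyloxy)-2H-chromen-6-yl]-8-(3-methylbut-2-en-1-yl)-7-(triisopropylsilyloxy)chroman
Product: 19 (3S)-3-(5-hydroxy-2,2-dimethyl-2H-chromen-6-yl)-8-(3-methylbut-2-en-1-yl)chroman-7-ol
Conditions: Bu4NF (2.5 equiv), AcOH (2.5 equiv), THF, 0 °C, under argon
Reagents that add atoms: none
Why: Fluoride cleavage of two aryl silyl ethers; the acetic acid buffer keeps the liberated electron-rich phenols protonated and so limits air oxidation, and nothing in the medium attacks the prenyl group, the chromene alkene or C3.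

## Compound list

1 | 2,4-dihydroxybenzaldehyde | O=Cc1ccc(O)cc1O | starting material
2 | prenyl bromide (1-bromo-3-methylbut-2-ene) | CC(C)=CCBr | starting material
3 | 2,4-dihydroxy-3-(3-methylbut-2-en-1-yl)benzaldehyde | CC(C)=CCc1c(O)ccc(C=O)c1O | intermediate
4 | 2-hydroxy-3-(3-methylbut-2-en-1-yl)-4-(triisopropylsilyloxy)benzaldehyde | CC(C)=CCc1c(O[Si](C(C)C)(C(C)C)C(C)C)ccc(C=O)c1O | intermediate
5 | 6-(hydroxymethyl)-2-(3-methylbut-2-en-1-yl)-3-(triisopropylsilyloxy)phenol | CC(C)=CCc1c(O[Si](C(C)C)(C(C)C)C(C)C)ccc(CO)c1O | intermediate
6 | sodium p-toluenesulfinate | [Na+].[O-]S(=O)c1ccc(C)cc1 | starting material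
7 | 2-(3-methylbut-2-en-1-yl)-6-[(4-methylphenyl)sulfonylmethyl]-3-(triisopropylsilyloxy)phenol | CC(C)=CCc1c(O[Si](C(C)C)(C(C)C)C(C)C)ccc(CS(=O)(=O)c2ccc(C)cc2)c1O | intermediate
8 | 3-methylbut-2-enal | CC(C)=CC=O | starting material
9 | 5-hydroxy-2,2-dimethyl-2H-chromene-6-carbaldehyde | O=Cc1ccc2c(c1O)C=CC(C)(C)O2 | intermediate
10 | 2,2-dimethyl-5-(triisopropylsilyloxy)-2H-chromene-6-carbaldehyde | O=Cc1ccc2c(c1O[Si](C(C)C)(C(C)C)C(C)C)C=CC(C)(C)O2 | intermediate
11 | 6-(2-methoxyethenyl)-2,2-dimethyl-5-(triisopropylsilyloxy)-2H-chromene (E/Z mixture) | COC=Cc1ccc2c(c1O[Si](C(C)C)(C(C)C)C(C)C)C=CC(C)(C)O2 | intermediate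
12 | 2-[2,2-dimethyl-5-(triisopropylsilyloxy)-2H-chromen-6-yl]acetaldehyde | O=CCc1ccc2c(c1O[Si](C(C)C)(C(C)C)C(C)C)C=CC(C)(C)O2 | intermediate
13 | 6-methylidene-2-(3-methylbut-2-en-1-yl)-3-(triisopropylsilyloxy)cyclohexa-2,4-dien-1-one (ortho-quinone methide, not isolated) | C=C1C=CC(O[Si](C(C)C)(C(C)C)C(C)C)=C(CC=C(C)C)C1=O | intermediate
14 | (S)-1-{(E)-2-[2,2-dimethyl-5-(triisopropylsilyloxy)-2H-chromen-6-yl]ethenyl}-2-[diphenyl(trimethylsilyloxy)methyl]pyrrolidine (enamine, not isolated) | C[Si](C)(C)OC(c1ccccc1)(c1ccccc1)[C@@H]1CCCN1/C=C/c1ccc2c(c1O[Si](C(C)C)(C(C)C)C(C)C)C=CC(C)(C)O2 | intermediate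
15 | (3S)-3-[2,2-dimethyl-5-(triisopropylsilyloxy)-2H-chromen-6-yl]-2-{(S)-2-[diphenyl(trimethylsilyloxy)methyl]pyrrolidin-1-yl}-8-(3-methylbut-2-en-1-yl)-7-(triisopropylsilyloxy)chroman (aminal, both C2 epimers, not isolated) | CC(C)=CCc1c(O[Si](C(C)C)(C(C)C)C(C)C)ccc2c1OC(N1CCC[C@H]1C(c1ccccc1)(c1ccccc1)O[Si](C)(C)C)[C@H](c1ccc3c(c1O[Si](C(C)C)(C(C)C)C(C)C)C=CC(C)(C)O3)C2 | intermediate
16 | (3S)-3-[2,2-dimethyl-5-(triisopropylsilyloxy)-2H-chromen-6-yl]-8-(3-methylbut-2-en-1-yl)-7-(triisopropylsilyloxy)chroman-2-ol (both C2 anomers) | CC(C)=CCc1c(O[Si](C(C)C)(C(C)C)C(C)C)ccc2c1OC(O)[C@H](c1ccc3c(c1O[Si](C(C)C)(C(C)C)C(C)C)C=CC(C)(C)O3)C2 | intermediate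
17 | (2S)-2-[2,2-dimethyl-5-(triisopropylsilyloxy)-2H-chromen-6-yl]-3-[2-hydroxy-3-(3-methylbut-2-en-1-yl)-4-(triisopropylsilyloxy)phenyl]propan-1-ol | CC(C)=CCc1c(O[Si](C(C)C)(C(C)C)C(C)C)ccc(C[C@H](CO)c2ccc3c(c2O[Si](C(C)C)(C(C)C)C(C)C)C=CC(C)(C)O3)c1O | intermediate
18 | (3S)-3-[2,2-dimethyl-5-(triisopropylsilyloxy)-2H-chromen-6-yl]-8-(3-methylbut-2-en-1-yl)-7-(triisopropylsilyloxy)chroman | CC(C)=CCc1c(O[Si](C(C)C)(C(C)C)C(C)C)ccc2c1OC[C@H](c1ccc3c(c1O[Si](C(C)C)(C(C)C)C(C)C)C=CC(C)(C)O3)C2 | intermediate
19 | (3S)-3-(5-hydroxy-2,2-dimethyl-2H-chromen-6-yl)-8-(3-methylbut-2-en-1-yl)chroman-7-ol | CC(C)=CCc1c(O)ccc2c1OC[C@H](c1ccc3c(c1O)C=CC(C)(C)O3)C2 | target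

## Step count and least certain steps

Total: 12 steps. Longest linear sequence: 8 steps (steps 1 to 4 or steps 5 to 8, then steps 9 to 12).

**Step 9 (key step).** Three processes may compete. The unsubstituted methide may oligomerise or benzylate the catalyst nitrogen faster than the enamine adds. Facial discrimination may be incomplete because the ortho-silyloxy aryl group twists the enamine. Configuration may also erode if the lactol reopens and the alpha-aryl aldehyde enolises under carbonate and amine before the reduction. The fallback replaces catalyst control by auxiliary control in a classical enolate alkylation; it sets out from 12 and 4 and returns at 17.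
- Pinnick oxidation of 12 (NaClO2, NaH2PO4, 2-methylbut-2-ene, t-BuOH/H2O) should give 2-[2,2-dimethyl-5-(triisopropylsilyloxy)-2H-chromen-6-yl]acetic acid F1.
- Its pivaloyl mixed anhydride acylates lithiated (S)-4-benzyloxazolidin-2-one to give (4S)-4-benzyl-3-{2-[2,2-dimethyl-5-(triisopropylsilyloxy)-2H-chromen-6-yl]acetyl}oxazolidin-2-one F2.
- In parallel, 4 is O-allylated (allyl bromide, K2CO3, DMF) to 2-(allyloxy)-3-(3-methylbut-2-en-1-yl)-4-(triisopropylsilyloxy)benzaldehyde F3.
- F3 is reduced (NaBH4) to [2-(allyloxy)-3-(3-methylbut-2-en-1-yl)-4-(triisopropylsilyloxy)phenyl]methanol F4 and converted (CBr4, PPh3) to 2-(allyloxy)-1-(bromomethyl)-3-(3-methylbut-2-en-1-yl)-4-(triisopropylsilyloxy)benzene F5.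
- The sodium Z-enolate of F2 (NaN(SiMe3)2, THF, −78 °C) is alkylated by F5 on the face away from the benzyl group. This should give the (2S)-imide (4S)-4-benzyl-3-{(2S)-3-[2-(allyloxy)-3-(3-methylbut-2-en-1-yl)-4-(triisopropylsilyloxy)phenyl]-2-[2,2-dimethyl-5-(triisopropylsilyloxy)-2H-chromen-6-yl]propanoyl}oxazolidin-2-one F6, which is not enolised further under these conditions.
- LiBH4 (THF, a little water, 0 °C) removes the auxiliary to give (2S)-3-[2-(allyloxy)-3-(3-methylbut-2-en-1-yl)-4-(triisopropylsilyloxy)phenyl]-2-[2,2-dimethyl-5-(triisopropylsilyloxy)-2H-chromen-6-yl]propan-1-ol F7.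
- Pd(PPh3)4 (zerovalent palladium, catalytic) with morpholine removes the allyl group to give 17.

**Step 1.** O-alkylation, alkylation at C5 and double alkylation compete with C3 alkylation, so the throughput of 3 may be low and its separation laborious. The fallback places the prenyl group by a sigmatropic shift; it sets out from 1 and returns at 3. The C4 hydroxyl of 1 is alkylated with 3-chloro-3-methylbut-1-yne (K2CO3, KI, CuI, acetone, below 50 °C) to 2-hydroxy-4-[(2-methylbut-3-yn-2-yl)oxy]benzaldehyde F8. The alkyne is semi-hydrogenated (H2, Pd on CaCO3 poisoned with Pb(OAc)2, quinoline) to 2-hydroxy-4-[(2-methylbut-3-en-2-yl)oxy]benzaldehyde F9. Aromatic Claisen rearrangement (N,N-diethylaniline, 120 °C) then delivers the prenyl group to C3 to give 3. The formyl-chelated hydroxyl fixes the double-bond character of the C3–C4 bond and so directs the shift to C3.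

**Step 8.** The aqueous acid may cleave the ortho silyl ether, after which the phenol closes onto the aldehyde to a benzofuran. It may also hydrate the chromene alkene, and the arylacetaldehyde may self-condense. The fallback reaches 12 without acid; it sets out from 10 and returns at 12. Wittig methylenation (Ph3PCH3Br, KOtBu, THF) gives 6-ethenyl-2,2-dimethyl-5-(triisopropylsilyloxy)-2H-chromene F10. Hydroboration with 9-BBN should select the monosubstituted vinyl group over the hindered chromene alkene, and NaBO3·4H2O then gives 2-[2,2-dimethyl-5-(triisopropylsilyloxy)-2H-chromen-6-yl]ethanol F11. Dess–Martin periodinane buffered with NaHCO3 gives 12.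

**Step 4.** The benzylic cation may alkylate the electron-rich ring of a second molecule (Friedel–Crafts self-condensation at the position para to the phenol) faster than sulfinate captures it, and the acid may close the prenyl group onto the phenol. The fallback generates the methide without acid; it sets out from 4 and returns at 7. Reductive amination of 4 (Me2NH·HCl, NaBH(OAc)3, 1,2-dichloroethane) gives the Mannich base 6-[(dimethylamino)methyl]-2-(3-methylbut-2-en-1-yl)-3-(triisopropylsilyloxy)phenol F12. N-Methylation (MeI, Et2O) gives [2-hydroxy-3-(3-methylbut-2-en-1-yl)-4-(triisopropylsilyloxy)phenyl]methyl-trimethylammonium iodide F13. Warming F13 with 6 in DMF (NaHCO3, rt to 50 °C) expels trimethylamine from the phenoxide, and sulfinate captures the methide to give 7.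

## Further compounds

F1 | step 9 | 2-[2,2-dimethyl-5-(triisopropylsilyloxy)-2H-chromen-6-yl]acetic acid | OC(=O)Cc1ccc2c(c1O[Si](C(C)C)(C(C)C)C(C)C)C=CC(C)(C)O2
F2 | step 9 | (4S)-4-benzyl-3-{2-[2,2-dimethyl-5-(triisopropylsilyloxy)-2H-chromen-6-yl]acetyl}oxazolidin-2-one | O=C(Cc1ccc2c(c1O[Si](C(C)C)(C(C)C)C(C)C)C=CC(C)(C)O2)N1[C@@H](Cc2ccccc2)COC1=O
F3 | step 9 | 2-(allyloxy)-3-(3-methylbut-2-en-1-yl)-4-(triisopropylsilyloxy)benzaldehyde | CC(C)=CCc1c(O[Si](C(C)C)(C(C)C)C(C)C)ccc(C=O)c1OCC=C
F4 | step 9 | [2-(allyloxy)-3-(3-methylbut-2-en-1-yl)-4-(triisopropylsilyloxy)phenyl]methanol | CC(C)=CCc1c(O[Si](C(C)C)(C(C)C)C(C)C)ccc(CO)c1OCC=C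
F5 | step 9 | 2-(allyloxy)-1-(bromomethyl)-3-(3-methylbut-2-en-1-yl)-4-(triisopropylsilyloxy)benzene | CC(C)=CCc1c(O[Si](C(C)C)(C(C)C)C(C)C)ccc(CBr)c1OCC=C
F6 | step 9 | (4S)-4-benzyl-3-{(2S)-3-[2-(allyloxy)-3-(3-methylbut-2-en-1-yl)-4-(triisopropylsilyloxy)phenyl]-2-[2,2-dimethyl-5-(triisopropylsilyloxy)-2H-chromen-6-yl]propanoyl}oxazolidin-2-one | CC(C)=CCc1c(O[Si](C(C)C)(C(C)C)C(C)C)ccc(C[C@H](C(=O)N2[C@@H](Cc3ccccc3)COC2=O)c2ccc3c(c2O[Si](C(C)C)(C(C)C)C(C)C)C=CC(C)(C)O3)c1OCC=C
F7 | step 9 | (2S)-3-[2-(allyloxy)-3-(3-methylbut-2-en-1-yl)-4-(triisopropylsilyloxy)phenyl]-2-[2,2-dimethyl-5-(triisopropylsilyloxy)-2H-chromen-6-yl]propan-1-ol | CC(C)=CCc1c(O[Si](C(C)C)(C(C)C)C(C)C)ccc(C[C@H](CO)c2ccc3c(c2O[Si](C(C)C)(C(C)C)C(C)C)C=CC(C)(C)O3)c1OCC=C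
F8 | step 1 | 2-hydroxy-4-[(2-methylbut-3-yn-2-yl)oxy]benzaldehyde | C#CC(C)(C)Oc1ccc(C=O)c(O)c1
F9 | step 1 | 2-hydroxy-4-[(2-methylbut-3-en-2-yl)oxy]benzaldehyde | C=CC(C)(C)Oc1ccc(C=O)c(O)c1
F10 | step 8 | 6-ethenyl-2,2-dimethyl-5-(triisopropylsilyloxy)-2H-chromene | C=Cc1ccc2c(c1O[Si](C(C)C)(C(C)C)C(C)C)C=CC(C)(C)O2
F11 | step 8 | 2-[2,2-dimethyl-5-(triisopropylsilyloxy)-2H-chromen-6-yl]ethanol | OCCc1ccc2c(c1O[Si](C(C)C)(C(C)C)C(C)C)C=CC(C)(C)O2
F12 | step 4 | 6-[(dimethylamino)methyl]-2-(3-methylbut-2-en-1-yl)-3-(triisopropylsilyloxy)phenol | CC(C)=CCc1c(O[Si](C(C)C)(C(C)C)C(C)C)ccc(CN(C)C)c1O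
F13 | step 4 | [2-hydroxy-3-(3-methylbut-2-en-1-yl)-4-(triisopropylsilyloxy)phenyl]methyl-trimethylammonium iodide | CC(C)=CCc1c(O[Si](C(C)C)(C(C)C)C(C)C)ccc(C[N+](C)(C)C)c1O.[I-]
A1 | alternative 1 | (3E,6S)-7-(tert-butyldimethylsilyloxy)-1-diazo-6-[5-(methoxymethoxy)-2,2-dimethyl-2H-chromen-6-yl]hept-3-en-2-one | [N-]=[N+]=CC(=O)/C=C/C[C@H](CO[Si](C)(C)C(C)(C)C)c1ccc2c(c1OCOC)C=CC(C)(C)O2
A2 | alternative 1 | triisopropyl[(5-methylhex-4-en-1-yn-1-yl)oxy]silane | CC(C)=CCC#CO[Si](C(C)C)(C(C)C)C(C)C
A3 | alternative 1 | 6-{(2S)-3-(tert-butyldimethylsilyloxy)-2-[5-(methoxymethoxy)-2,2-dimethyl-2H-chromen-6-yl]propyl}-2-(3-methylbut-2-en-1-yl)-3-(triisopropylsilyloxy)phenol | CC(C)(C)[Si](C)(C)OC[C@H](c1ccc2c(c1OCOC)C=CC(C)(C)O2)Cc1ccc(O[Si](C(C)C)(C(C)C)C(C)C)c(CC=C(C)C)c1O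
A4 | alternative 2 | 3-(tert-butyldimethylsilyloxy)-6-{2-[5-(tert-butyldimethylsilyloxy)-2,2-dimethyl-2H-chromen-6-yl]prop-2-en-1-yl}-2-(3-methylbut-2-en-1-yl)phenol | C=C(Cc1ccc(O[Si](C)(C)C(C)(C)C)c(CC=C(C)C)c1O)c1ccc2c(c1O[Si](C)(C)C(C)(C)C)C=CC(C)(C)O2
A5 | alternative 2 | (3S)-7-(tert-butyldimethylsilyloxy)-3-[5-(tert-butyldimethylsilyloxy)-2,2-dimethyl-2H-chromen-6-yl]-8-(3-methylbut-2-en-1-yl)chroman | CC(C)=CCc1c(O[Si](C)(C)C(C)(C)C)ccc2c1OC[C@H](c1ccc3c(c1O[Si](C)(C)C(C)(C)C)C=CC(C)(C)O3)C2
A6 | alternative 3 | 3-(tert-butyldimethylsilyloxy)-2-(3-methylbut-2-en-1-yl)-6-(trifluoromethylsulfonyloxy)phenyl 2,2-dimethylpropanoate | CC(C)=CCc1c(O[Si](C)(C)C(C)(C)C)ccc(OS(=O)(=O)C(F)(F)F)c1OC(=O)C(C)(C)C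
A7 | alternative 3 | [5-(methoxymethoxy)-2,2-dimethyl-2H-chromen-6-yl]lithium | [Li]c1ccc2c(c1OCOC)C=CC(C)(C)O2
A8 | alternative 3 | 2-ethenyl-4,4,5,5-tetramethyl-1,3,2-dioxaborolane | C=CB1OC(C)(C)C(C)(C)O1
A9 | alternative 3 | 3-(tert-butyldimethylsilyloxy)-6-{(2S)-2-[5-(methoxymethoxy)-2,2-dimethyl-2H-chromen-6-yl]-2-(4,4,5,5-tetramethyl-1,3,2-dioxaborolan-2-yl)ethyl}-2-(3-methylbut-2-en-1-yl)phenyl 2,2-dimethylpropanoate | CC1(C)OB(OC1(C)C)[C@H](c1ccc2c(c1OCOC)C=CC(C)(C)O2)Cc1ccc(O[Si](C)(C)C(C)(C)C)c(CC=C(C)C)c1OC(=O)C(C)(C)C
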